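**Retrosynthetic overview** (ring labels: A = trioxygenated ring, B = para-phenylene, C = 1,2,3-trisubstituted ring, D = ortho-phenylene)
1. The target comes from its di-O-methyl ether (OMe on ring A C-4 and ring C C-3) by one global BBr3 demethylation.
2. The 17-membered ring is the only ring formed and is closed last, at the A–O–B diaryl ether, by an intramolecular Ullmann coupling. Ring A enters as a C2v-symmetric 3,5-dihydroxy-4-methoxyphenyl unit: either homotopic OH closes to the same product, and the OH left over is the target's own free OH, so no protecting group is needed.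
3. The open-chain bromo-diol is obtained by diimide reduction of a bis-stilbene; the two CH2CH2 bridges come from two Wittig olefinations.
4. The C–O–D ether comes from SNAr of an o-vanillin-derived phenol on 2-fluorobenzaldehyde.
5. Building blocks: o-vanillin, 2-fluorobenzaldehyde, (4-bromobenzyl)triphenylphosphonium bromide and 3,5-dihydroxy-4-methoxybenzyl alcohol.

Assumption: the target SMILES has no stereocentre and no stereogenic double bond, and the macrocycle is taken as conformationally mobile, so the compound is achiral and no stereocontrol is required. The stilbene intermediates are carried as E/Z mixtures (SMILES written without alkene geometry), since both isomers converge in step 5.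

**Step 1**
Reactants: 1 3,5-dihydroxy-4-methoxybenzyl alcohol
Product: 2 (3,5-dihydroxy-4-methoxybenzyl)triphenylphosphonium bromide
Conditions: Ph3P·HBr (1.05 equiv), MeCN, reflux, 3 h; salt collected by filtration
Reagents that add atoms: triphenylphosphine hydrobromide, [Br-].[PH+](c1ccccc1)(c1ccccc1)c1ccccc1
Why: SN1-type phosphonium salt formation: HBr ionises the benzylic alcohol (cation stabilised by the para-methoxy group) and PPh3 traps it faster than the ring can, so the meta-phenols need no protection.

**Step 2**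
Reactants: 3 o-vanillin (2-hydroxy-3-methoxybenzaldehyde); 4 (4-bromobenzyl)triphenylphosphonium bromide
Product: 6 2-[2-(4-bromophenyl)ethenyl]-6-methoxyphenol (E/Z mixture), via ylide 5 (not isolated)
Conditions: KOtBu (2.2 equiv), THF, 0 °C to rt; 1 M HCl work-up
Reagents that add atoms: none
Why: Wittig olefination with a semi-stabilised benzylic ylide; the second equivalent of base holds the phenol as its phenoxide, and the alkene geometry is irrelevant because the double bond is saturated in step 5.

**Step 3**
Reactants: 6 2-[2-(4-bromophenyl)ethenyl]-6-methoxyphenol; 7 2-fluorobenzaldehyde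
Product: 8 2-{2-[2-(4-bromophenyl)ethenyl]-6-methoxyphenoxy}benzaldehyde
Conditions: K2CO3 (2 equiv), 7 (1.5 equiv), DMF, 130 °C, N2
Reagents that add atoms: none
Why: SNAr (addition–elimination through a Meisenheimer complex) of the phenoxide on the fluoride activated by the ortho-formyl group; the unactivated aryl bromide is inert.

**Step 4**
Reactants: 8 2-{2-[2-(4-bromophenyl)ethenyl]-6-methoxyphenoxy}benzaldehyde; 2 (3,5-dihydroxy-4-methoxybenzyl)triphenylphosphonium bromide
Product: 10 5-[2-(2-{2-[2-(4-bromophenyl)ethenyl]-6-methoxyphenoxy}phenyl)ethenyl]-2-methoxybenzene-1,3-diol (E/Z mixtures), via phenoxide ylide 9 (not isolated)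
Conditions: 2 (1.2 equiv), KOtBu (3.6 equiv), THF/DMF, 0 °C to rt; 1 M HCl work-up
Reagents that add atoms: none
Why: Wittig olefination without protecting groups: the two phenoxides are meta to the ylide carbon, so they are not conjugated with it and cannot form a quinone methide, and the non-enolisable aldehyde tolerates the excess base.

**Step 5**
Reactants: 10 5-[2-(2-{2-[2-(4-bromophenyl)ethenyl]-6-methoxyphenoxy}phenyl)ethenyl]-2-methoxybenzene-1,3-diol
Product: 11 5-[2-(2-{2-[2-(4-bromophenyl)ethyl]-6-methoxyphenoxy}phenyl)ethyl]-2-methoxybenzene-1,3-diol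
Conditions: TsNHNH2 (10 equiv, in portions), NaOAc (12 equiv), THF/H2O 1:1, reflux, 16 h
Reagents that add atoms: none
Why: Diimide reduction: concerted syn hydrogen transfer saturates both non-polar C=C bonds of all geometric isomers and leaves the aryl bromide, which hydrogenation over Pd would remove; no stereocentre is formed.

**Step 6**
Reactants: 11 5-[2-(2-{2-[2-(4-bromophenyl)ethyl]-6-methoxyphenoxy}phenyl)ethyl]-2-methoxybenzene-1,3-diol
Product: 12 di-O-methyl macrocycle (the target with OMe on ring A C-4 and on ring C C-3, one free OH on ring A)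
Conditions: CuI (0.3 equiv), N,N-dimethylglycine·HCl (0.9 equiv), Cs2CO3 (4 equiv), degassed 1,4-dioxane, 100 °C, syringe-pump addition to 2 mM, Ar
Reagents that add atoms: none
Why: Intramolecular Ullmann diaryl ether coupling that breaks the local C2v symmetry of ring A: both OH groups are homotopic, so either one closes to the same 17-membered ring, the ring C oxygen is methylated and cannot compete, and high dilution suppresses oligomers.

**Step 7**
Reactants: 12 di-O-methyl macrocycle
Product: 13 target CNP0290892.0 (macrocyclic bis(bibenzyl) triphenol)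
Conditions: BBr3 (6 equiv), CH2Cl2, −78 °C to rt; then MeOH/H2O
Reagents that add atoms: none
Why: Lewis-acid-mediated demethylation (bromide attacks the methyl of the boron-complexed ether) cleaves both aryl methyl ethers, whereas the diaryl ethers resist BBr3; the target has no stereocentre to set.

**Compound list**
1 | 3,5-dihydroxy-4-methoxybenzyl alcohol | COc1c(O)cc(CO)cc1O | starting material
2 | (3,5-dihydroxy-4-methoxybenzyl)triphenylphosphonium bromide | COc1c(O)cc(C[P+](c2ccccc2)(c2ccccc2)c2ccccc2)cc1O.[Br-] | intermediate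
3 | o-vanillin (2-hydroxy-3-methoxybenzaldehyde) | COc1cccc(C=O)c1O | starting material
4 | (4-bromobenzyl)triphenylphosphonium bromide | Brc1ccc(C[P+](c2ccccc2)(c2ccccc2)c2ccccc2)cc1.[Br-] | starting material
5 | (4-bromobenzylidene)triphenylphosphorane (ylide, not isolated) | Brc1ccc(C=P(c2ccccc2)(c2ccccc2)c2ccccc2)cc1 | intermediate
6 | 2-[2-(4-bromophenyl)ethenyl]-6-methoxyphenol (E/Z mixture) | COc1cccc(C=Cc2ccc(Br)cc2)c1O | intermediate
7 | 2-fluorobenzaldehyde | O=Cc1ccccc1F | starting material
8 | 2-{2-[2-(4-bromophenyl)ethenyl]-6-methoxyphenoxy}benzaldehyde (E/Z mixture) | COc1cccc(C=Cc2ccc(Br)cc2)c1Oc1ccccc1C=O | intermediate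
9 | dipotassium 2-methoxy-5-[(triphenylphosphoranylidene)methyl]benzene-1,3-diolate (phenoxide ylide, not isolated) | COc1c([O-])cc(C=P(c2ccccc2)(c2ccccc2)c2ccccc2)cc1[O-].[K+].[K+] | intermediate
10 | 5-[2-(2-{2-[2-(4-bromophenyl)ethenyl]-6-methoxyphenoxy}phenyl)ethenyl]-2-methoxybenzene-1,3-diol (E/Z mixtures) | COc1cccc(C=Cc2ccc(Br)cc2)c1Oc1ccccc1C=Cc1cc(O)c(OC)c(O)c1 | intermediate
11 | 5-[2-(2-{2-[2-(4-bromophenyl)ethyl]-6-methoxyphenoxy}phenyl)ethyl]-2-methoxybenzene-1,3-diol | COc1cccc(CCc2ccc(Br)cc2)c1Oc1ccccc1CCc1cc(O)c(OC)c(O)c1 | intermediate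
12 | di-O-methyl macrocycle (OMe on ring A C-4 and ring C C-3) | Oc1cc2cc(c1OC)Oc1ccc(cc1)CCc1cccc(OC)c1Oc1ccccc1CC2 | intermediate
13 | CNP0290892.0 | Oc1cc2cc(c1O)Oc1ccc(cc1)CCc1cccc(O)c1Oc1ccccc1CC2 | target

**Totals**
Total steps: 7. Longest linear sequence: 6 steps (3 → 6 → 8 → 10 → 11 → 12 → 13); step 1 is a one-step side branch.

**Steps most likely to fail, with fallbacks**

Step 6 (macrocyclic Ullmann coupling; oligomerisation or hydrodebromination may dominate). The fallback sets out from aldehyde 8 and diol 1 and returns at 12, closing the ring at the A–D carbon–carbon bridge instead of at the ether. Intermolecular coupling of the aryl bromide of 8 with excess 1 (3 equiv; CuI, picolinic acid, K3PO4, DMSO, 90 °C) mono-arylates the symmetric diol and gives 2-{2-[2-(4-{3-hydroxy-5-(hydroxymethyl)-2-methoxyphenoxy}phenyl)ethenyl]-6-methoxyphenoxy}benzaldehyde F1. Ph3P·HBr in refluxing MeCN converts its benzylic alcohol into {3-[4-(2-{2-(2-formylphenoxy)-3-methoxyphenyl}ethenyl)phenoxy]-5-hydroxy-4-methoxybenzyl}triphenylphosphonium bromide F2. Slow addition of F2 to NaOMe in MeOH/CH2Cl2 (1 mM) closes the ring by intramolecular Wittig reaction to the macrocyclic bis-stilbene F3 (both bridges CH=CH, E/Z mixture). H2 over Pd/C in EtOAc then saturates both alkenes and gives 12.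

Step 4 (Wittig reaction of a phosphonium salt carrying two free phenols; the doubly charged phenoxide ylide may be insoluble or sluggish). The fallback sets out from 8 and 1 and returns at 10 with the polarity of the olefination reversed. NaBH4 (MeOH, 0 °C) reduces 8 to (2-{2-[2-(4-bromophenyl)ethenyl]-6-methoxyphenoxy}phenyl)methanol F4, and Ph3P·HBr (MeCN, reflux) turns it into (2-{2-[2-(4-bromophenyl)ethenyl]-6-methoxyphenoxy}benzyl)triphenylphosphonium bromide F5. Activated MnO2 (EtOAc, rt) oxidises 1 to 3,5-dihydroxy-4-methoxybenzaldehyde F6. Wittig reaction of the now neutral ylide of F5 with F6 (KOtBu 3.2 equiv, THF/DMF) gives 10.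

Step 3 (SNAr of a 2,6-disubstituted phenoxide on an only moderately activated fluoride at 130 °C, with possible aldehyde side reactions). The fallback sets out from 3 and returns at 8, making the ether before the olefination and using a nitrile as the activating group. o-Vanillin 3 and 2-fluorobenzonitrile (K2CO3, DMF, 100 °C) give 2-(2-formyl-6-methoxyphenoxy)benzonitrile F7. Wittig reaction with 4 (KOtBu 1.1 equiv, THF) gives 2-{2-[2-(4-bromophenyl)ethenyl]-6-methoxyphenoxy}benzonitrile F8. DIBAL-H (toluene, −78 °C, then aqueous HCl) reduces the nitrile to aldehyde 8.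

**Further compounds**
F1 | step 6 | 2-{2-[2-(4-{3-hydroxy-5-(hydroxymethyl)-2-methoxyphenoxy}phenyl)ethenyl]-6-methoxyphenoxy}benzaldehyde | COc1cccc(C=Cc2ccc(Oc3cc(CO)cc(O)c3OC)cc2)c1Oc1ccccc1C=O
F2 | step 6 | {3-[4-(2-{2-(2-formylphenoxy)-3-methoxyphenyl}ethenyl)phenoxy]-5-hydroxy-4-methoxybenzyl}triphenylphosphonium bromide | COc1cccc(C=Cc2ccc(Oc3cc(C[P+](c4ccccc4)(c4ccccc4)c4ccccc4)cc(O)c3OC)cc2)c1Oc1ccccc1C=O.[Br-]
F3 | step 6 | macrocyclic bis-stilbene (12 with both bridges as CH=CH) | Oc1cc2cc(c1OC)Oc1ccc(cc1)C=Cc1cccc(OC)c1Oc1ccccc1C=C2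
F4 | step 4 | (2-{2-[2-(4-bromophenyl)ethenyl]-6-methoxyphenoxy}phenyl)methanol | COc1cccc(C=Cc2ccc(Br)cc2)c1Oc1ccccc1CO
F5 | step 4 | (2-{2-[2-(4-bromophenyl)ethenyl]-6-methoxyphenoxy}benzyl)triphenylphosphonium bromide | COc1cccc(C=Cc2ccc(Br)cc2)c1Oc1ccccc1C[P+](c1ccccc1)(c1ccccc1)c1ccccc1.[Br-]
F6 | step 4 | 3,5-dihydroxy-4-methoxybenzaldehyde | COc1c(O)cc(C=O)cc1O
F7 | step 3 | 2-(2-formyl-6-methoxyphenoxy)benzonitrile | COc1cccc(C=O)c1Oc1ccccc1C#N
F8 | step 3 | 2-{2-[2-(4-bromophenyl)ethenyl]-6-methoxyphenoxy}benzonitrile | COc1cccc(C=Cc2ccc(Br)cc2)c1Oc1ccccc1C#N
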